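## Structural features

The target is a germacranolide: a ten-membered carbocycle (C1–C10) with a cis-fused α-methylene-γ-butyrolactone across C6–C7 (C11, C12, C13), an exocyclic methylene at C10 (C14), a Z-trisubstituted C4=C5 alkene carrying the C15 methyl group, free carbinols at C1 and C3, and an angelate at C8. Of the five stereocentres, C6, C7 and C8 are contiguous and carry the lactone oxygen, C11 and the ester oxygen on one face; C1 and C3 flank the C2 methylene and are both allylic. The fragile groups are the α-methylene lactone (Michael acceptor, reducible), the angelate (isomerizes to the tiglate and is base-labile) and the two allylic alcohols; any C10 ketone precursor is α- and β-oxygenated and so prone to epimerization and elimination. The real difficulty is forming a ten-membered ring that contains a Z alkene while controlling five stereocentres on a conformationally mobile ring. The key step exploits the fact that C4 and C10 lie across the ring: a transannular C4–C10 bond turns the ring into a bicyclo[5.3.0]decane (five-membered ring C4–C3–C2–C1–C10, seven-membered ring C4–C5–C6–C7–C8–C9–C10). On this rigid bicycle the stereocentres can be set, and heterolytic cleavage of the shared bond returns the ten-membered ring with the C4=C5 alkene and a C10 carbonyl, the precursor of the C10=C14 methylene. The Z geometry translates into a cis ring fusion of that bicycle.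

## Logic of the disconnections

40 ⇒ 39 ⇒ 36 + 37. The two O–Si bonds at C1/C3 and the C8–O acyl bond are cut last, because the angelate is the group most prone to isomerization and the allylic carbinols are best kept masked. This leaves 36 with a single free hydroxyl. The forward steps must acylate without Z→E isomerization and desilylate without base.

36 ⇒ 35 ⇒ 32 ⇒ 31. The C11=C13 and C10=C14 bonds are cut. Neither exocyclic alkene would survive SmI2 or strong base, and both map onto carbonyl chemistry (lactone α-CH2, C10 ketone). The gain is that 31 carries exactly the carbonyl that the fragmentation produces. The demand is a non-basic methylenation of an α-silyloxy ketone and a lactone enolate Mannich reaction before any angelate is present.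

31 ⇒ 29 (key). The C4–C10 bond is reconnected, C5 receives a sulfonate and C10 a hydroxyl. The ten-membered ring is thereby replaced by a rigid hydroazulene in which C1, C3, C6, C7 and C8 are fixed by ring constraints. The forward step needs the C5–O bond anti-periplanar to C4–C10 with C3 gauche to C6. This is only possible in a cis-fused bicycle, so 29 has the C4 methyl and the C10 hydroxyl on the same face and C3 and the C5 mesylate on the same face. A trans-fused isomer would hold C3 anti to C6 and could only lead to the E alkene.

29 ⇒ 28 ⇒ 27 ⇒ 26 ⇒ 25. The C8–H bond is cut (carbinol from ketone). The C8 oxygen must be cis to the C7 branch, which no intermolecular addition to C8 would deliver. A ketone at C8 lets the tertiary C10 hydroxyl direct hydride to the correct face. The gain is that the C8 configuration of all earlier compounds is irrelevant; the cost is a protect/deprotect pair.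

25 ⇒ 24 ⇒ 23. The C1–C10 bond is cut (pinacol). One step creates the five-membered ring, the tertiary C10 carbinol that later drives the fragmentation, and the C1 carbinol. The demand is a cis diol and a cis ring fusion.

23 ⇒ 22 ⇒ 20. The C8–O bond is cut back to the enone and the C1 aldehyde is masked as an acetal. This gives a cycloheptenone whose β-carbon is C8.

20 ⇒ 16 + 17. The C7–C11 and O6–C12 bonds are cut. The cis C6–O/C7–C pair is traced to a vinyl epoxide and a two-carbon malonate-type nucleophile. The forward step must attack C7 (not C9) with net retention.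

16 ⇒ 14 ⇒ 13. The C8–O bridge bond is re-formed (retro-E1cB) and the epoxide oxygen is removed. In 13 the single bridging oxygen holds C5 and C8, and the exo face of C6=C7 is the face that the lactone oxygen needs. The forward opening requires that only C9 be enolizable (C4 is quaternary) and that the C5 alkoxide be trapped.

13 ⇒ 12 ⇒ 8 + 10. The C4–C3 bond and the C15–H bond are cut (reductive aldol). The quaternary C4 and the C3 carbinol arise together from a regiodefined enolate. The demand is attack on the face of the oxygen bridge and anti topicity.

8 ⇒ 6 ⇒ 4. The C4–C15 bond is cut. Desymmetrization of meso 4 at this point sets the absolute configuration of the whole route with a single chiral reagent.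

4 ⇒ 3 ⇒ 1 + 2. The C4–C5 and C8–C9 bonds are cut ([4+3] cycloaddition). This reduces the seven-membered ring to two commercial compounds; the chlorines are removed reductively.

10 ⇒ 9. The aldehyde is taken back to the commercial ester by partial reduction.

## Other disconnections considered

Alternative 1: The cut removes the two C–O bonds at C6 and C3 of A1 and leads back to the ten-membered 3,5-diene acid A2. In the forward step palladium diacetate, reoxidized by benzoquinone in the presence of lithium acetate and a little lithium chloride, activates the diene; the C12 carboxylate adds to C6, acetate adds to C3 of the π-allyl intermediate, and C4=C5 remains.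
- In favour: one oxidation would build the lactone and the C3–O bond and fix the Z alkene inside the π-allyl unit. It is the most oxidation-economical of the four plans, and A1 is only two deprotections and no skeletal step away from 40; on this last point it is better than the chosen plan.
- Against: A2 already contains the ten-membered ring, so ring formation is only postponed. A2 carries three further alkenes (C10=C14, the acrylic acid, the angelate) that can compete for divalent palladium. Two stereocentres (C6 relative to C7, C3 relative to C1) would be decided at once by facial selectivity on a flexible ring. The C3 acetate would have to be removed next to an angelate.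
- Comparison: the chosen plan fixes all five stereocentres on rigid bicycles before the medium ring exists; alternative 1 sets two of them on the medium ring. Mechanistically both steps are stereospecific in principle. Overall step economy is expected to be equal or worse once a route to A2 is added.

Alternative 2: The cut is C3–C4; A3 would come from the open-chain lactone A4, which carries a Z vinyl iodide at C4 and the C3 aldehyde. In the forward step CrCl2 with a catalytic amount of NiCl2 converts the vinyl iodide into a vinylchromium species that adds to the aldehyde (Nozaki–Hiyama–Kishi), forming C3–C4, the C3 carbinol and the ring.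
- In favour: the plan is convergent and the reaction tolerates lactone, angelate and exocyclic alkenes. The Z geometry is carried over from the iodide. A3 is one desilylation from 40, so no late methylenations are needed; in end-game step count and functional-group tolerance it is better than the chosen plan.
- Against: closing a ten-membered ring by bond formation needs high dilution and competes with oligomerization. The C3 configuration would be set during the cyclization under substrate control. The β-silyloxy aldehyde can eliminate, and chromium is used in large excess.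
- Comparison: the chosen plan reveals the ring by breaking a bond (no entropic penalty) and has C3 in place beforehand; alternative 2 is shorter after the ring is made but leaves its two hardest issues (ring closure, C3) to one step.

Alternative 3: The cut is C1–C2; A5 would arise by Claisen rearrangement of the ten-membered 2-methylene cyclic enol ether A6, itself made by methylenation of a ten-membered lactone. On heating, C2 bonds to C1 and O–C14 breaks, giving the C3 ketone, the C10=C14 methylene and the carbocycle.
- In favour: macrolactonization is usually easier than carbocyclization. The shift makes C1–C2, the exocyclic methylene and a C3 carbonyl in one thermal step and transfers enol ether geometry into C1. It delivers C14 without a separate methylenation, a point on which it is better than the chosen plan.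
- Against: a ten-membered lactone is still strained to close. C1 depends on the enol ether geometry and on chair versus boat in a ring-constrained transition state. C3 arrives as a Z-enone carbonyl that must be reduced 1,2 with facial control on the medium ring and may isomerize.
- Comparison: both plans avoid direct C–C macrocyclization and both rely on a stereospecific reorganization; the chosen plan has C1 and C3 fixed before the ring is opened, alternative 3 creates them on the medium ring. In protecting-group logic the two are equal.

Key step: step 19

Remark on the fragmentation substrate: a trans-fused bicyclo[5.3.0]decane cannot give the 4Z alkene, because with the C5 sulfonate anti to C4–C10 its C3 lies anti to C6. Compound 29 is therefore cis-fused.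

Assumption: the (R,R) lithium amide is taken to remove the α-proton at the carbon that becomes C4; if the sense of induction is the opposite, the (S,S) amide is used and nothing else changes.

Convention: positions carry the numbering of 40. "β" is the face of the seven-membered ring that carries the oxygen bridge (later the C6 oxygen); "α" is the opposite face.

## Route

Step 1
Reactants: 1 furan; 2 1,1,3-trichloroacetone
Product: 3 2,4-dichloro-8-oxabicyclo[3.2.1]oct-6-en-3-one (mixture of C–Cl epimers)
Conditions: Et3N, CF3CH2OH, 0 °C → rt (furan in excess)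
Reagents that add atoms: none
Why: Triethylamine converts 2 into a 1,3-dichloro-2-oxyallyl cation that adds across C2/C5 of furan in a [4+3] cycloaddition; the C–Cl configurations do not matter because both chlorines are removed next.

Step 2
Reactants: 3 2,4-dichloro-8-oxabicyclo[3.2.1]oct-6-en-3-one
Product: 4 meso-8-oxabicyclo[3.2.1]oct-6-en-3-one (C10 ketone, C4 and C9 methylenes, C5 and C8 bridgeheads, C6=C7)
Conditions: Zn(Cu), NH4Cl, MeOH, rt
Reagents that add atoms: none
Why: Zinc reduces both α-chloro ketone C–Cl bonds through zinc enolates that NH4Cl protonates (reductive dehalogenation), giving the meso ketone.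

Step 3
Reactants: 4 meso-8-oxabicyclo[3.2.1]oct-6-en-3-one
Product: 6 C4 Mannich base (4β-dimethylaminomethyl ketone), via trimethylsilyl enol ether 5 (not isolated)
Conditions: [(R)-PhCH(Me)]2NLi (from the amine and n-BuLi), LiCl, Me3SiCl, THF, −100 °C; then CH2=NMe2+ I−, CH2Cl2, rt; aq. NaHCO3
Reagents that add atoms: dimethyl(methylidene)ammonium iodide, C=[N+](C)C.[I-]
Why: The chiral lithium amide removes one of the two enantiotopic axial α-protons of meso 4 (enantioselective deprotonation with internal silyl quench), which fixes the absolute configuration of the whole route; the enol ether then undergoes a Mannich reaction with the iminium salt on the face of the oxygen bridge.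

Step 4
Reactants: 6 C4 Mannich base
Product: 8 4(15)-methylene ketone (2-methylene-8-oxabicyclo[3.2.1]oct-6-en-3-one, single enantiomer), via trimethylammonium iodide 7 (not isolated)
Conditions: MeI, CH2Cl2, rt; then aq. NaHCO3, CH2Cl2, rt
Reagents that add atoms: none
Why: Quaternization turns the amine into a leaving group and mild base induces E1cB loss of trimethylamine (Mannich base elimination); the ammonium group leaves far faster than the β-oxygen bridge.

Step 5
Reactants: 9 methyl 3,3-dimethoxypropanoate
Product: 10 3,3-dimethoxypropanal
Conditions: i-Bu2AlH, CH2Cl2, −78 °C; Rochelle salt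
Reagents that add atoms: none
Why: Low-temperature i-Bu2AlH reduction stops at the tetrahedral aluminium hemiacetal, which releases the aldehyde on work-up (partial reduction of an ester).

Step 6
Reactants: 8 4(15)-methylene ketone; 10 3,3-dimethoxypropanal
Product: 12 aldol adduct (C4 quaternary: methyl α and 1-hydroxy-3,3-dimethoxypropyl chain β; C3 carbinol), via lithium enolate 11 (not isolated)
Conditions: LiBH(s-Bu)3, THF, −78 °C; then 10, −78 °C; aq. NH4Cl
Reagents that add atoms: none
Why: Conjugate hydride addition to the exocyclic enone gives the tetrasubstituted enolate 11 regiospecifically and its aldol addition to 10 forms C4–C3 (reductive aldol); the aldehyde approaches C4 axially on the face of the oxygen bridge, away from the two-carbon bridge, and a closed Zimmerman–Traxler transition state with the aldehyde chain equatorial sets C3 (oxygen anti to C5 along the chain C10–C4–C3–C2).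

Step 7
Reactants: 12 aldol adduct
Product: 13 C3 tert-butyldimethylsilyl ether of 12
Conditions: t-BuMe2SiOTf, 2,6-lutidine, CH2Cl2, −78 °C
Reagents that add atoms: tert-butyldimethylsilyl trifluoromethanesulfonate, CC(C)(C)[Si](C)(C)OS(=O)(=O)C(F)(F)F
Why: The silyl triflate with a hindered base silylates the hindered secondary carbinol at low temperature and blocks retro-aldol cleavage; the dimethyl acetal survives at −78 °C.

Step 8
Reactants: 13 C3 silyl ether
Product: 14 6β,7β-epoxide of 13 (epoxide on the face of the oxygen bridge)
Conditions: dimethyldioxirane, acetone, 0 °C → rt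
Reagents that add atoms: dimethyldioxirane, CC1(C)OO1
Why: The dioxirane epoxidizes the bicyclic alkene from the exo face, the face of the oxygen bridge, without Baeyer–Villiger oxidation of the ketone; this puts the future C6 oxygen cis to the C5 oxygen.

Step 9
Reactants: 14 6β,7β-epoxide
Product: 16 6β,7β-epoxy-cyclohept-8-en-10-one with C5β mesylate, via lithium C5 alkoxide 15 (not isolated)
Conditions: LiN(SiMe3)2, THF, −78 → −30 °C; then MeSO2Cl, −30 °C
Reagents that add atoms: methanesulfonyl chloride, CS(=O)(=O)Cl
Why: Only C9 can be enolized, and its enolate expels the axial C8–O bond (E1cB, retro-oxa-Michael), which opens the bridge to the cycloheptenone and leaves the oxygen on C5 with its configuration untouched; capture of alkoxide 15 as the mesylate stops re-addition to the enone and installs the later nucleofuge.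

Step 10
Reactants: 16 epoxy enone mesylate; 17 Meldrum's acid (2,2-dimethyl-1,3-dioxane-4,6-dione)
Product: 20 cis-fused 12,6-lactone of the cyclohept-8-en-10-one (C11 on C7β), via alkylated Meldrum's acid 18 (not isolated), via carboxy lactone 19 (not isolated)
Conditions: Pd(PPh3)4 (5 mol %), THF, rt; then pyridine, 90 °C
Reagents that add atoms: none
Why: Zerovalent palladium ionizes the allylic C7–O bond of the vinyl epoxide with inversion and the soft carbanion of 17 attacks C7 anti to the metal (Tsuji–Trost alkylation, net retention), so C11 ends up cis to the C6 oxygen; attack at C7 rather than C9 keeps the enone conjugated, and on heating the C6 hydroxyl opens the dioxanedione (loss of acetone) and the malonic half-acid 19 loses CO2.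

Step 11
Reactants: 20 lactone enone
Product: 22 8α-hydroxy-10-ketone, via 8α-pinacolboryl ketone 21 (not isolated)
Conditions: CuCl (5 mol %), bis[2-(diphenylphosphino)phenyl] ether, NaOt-Bu (cat.), B2pin2, MeOH, THF, rt; then NaBO3·4H2O, THF–H2O, rt
Reagents that add atoms: sodium perborate, [Na+].[O-]OB=O
Why: A copper boryl species adds to the β-carbon C8 of the enone anti to the C7 substituent (conjugate borylation) and perborate oxidizes the C–B bond with retention; the C8 configuration made here is immaterial because C8 passes through a ketone in steps 16 and 17.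

Step 12
Reactants: 22 8α-hydroxy-10-ketone
Product: 23 8α-triethylsilyloxy keto aldehyde (C1 aldehyde, C10 ketone)
Conditions: Et3SiOTf, 2,4,6-collidine, CH2Cl2, 0 °C; then H2O
Reagents that add atoms: triethylsilyl trifluoromethanesulfonate, CC[Si](CC)(CC)OS(=O)(=O)C(F)(F)F; water, O
Why: The silyl triflate silylates the C8 hydroxyl and, together with the hindered pyridine, converts the dimethyl acetal into a pyridinium N,O-acetal that water hydrolyses to the aldehyde without acid, so the silyl ethers, the mesylate and the ketone are untouched.

Step 13
Reactants: 23 keto aldehyde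
Product: 24 cis-fused bicyclo[5.3.0]decane 1,10-diol (C10 hydroxyl α, C1 hydroxyl cis to it)
Conditions: SmI2, t-BuOH, THF, −78 °C; aq. NH4Cl
Reagents that add atoms: none
Why: SmI2 reduces the aldehyde to a ketyl that adds to the C10 ketone (intramolecular pinacol coupling, 5-exo); the chain on C4 must be axial to reach C10, so the new bond forms on its own face (cis ring fusion, C10 hydroxyl cis to the methyl group), and chelation of both oxygens to trivalent samarium gives the cis-1,10-diol.

Step 14
Reactants: 24 1,10-diol
Product: 25 C1 tert-butyldimethylsilyl ether (C10 hydroxyl free)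
Conditions: t-BuMe2SiOTf, 2,6-lutidine, CH2Cl2, −78 °C
Reagents that add atoms: tert-butyldimethylsilyl trifluoromethanesulfonate, CC(C)(C)[Si](C)(C)OS(=O)(=O)C(F)(F)F
Why: At −78 °C the silyl triflate discriminates the secondary C1 hydroxyl from the tertiary C10 hydroxyl, which must stay free as the later electron donor.

Step 15
Reactants: 25 C1 silyl ether
Product: 26 8α-alcohol
Conditions: pyridinium p-toluenesulfonate, MeOH–CH2Cl2, 0 °C
Reagents that add atoms: none
Why: Mild acidic methanolysis removes the triethylsilyl ether while the two secondary tert-butyldimethylsilyl ethers, the mesylate and the lactone are stable (selective desilylation).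

Step 16
Reactants: 26 8α-alcohol
Product: 27 8-ketone (10-hydroxy-8-one)
Conditions: Dess–Martin periodinane, NaHCO3, CH2Cl2, rt
Reagents that add atoms: none
Why: Dess–Martin oxidation converts the only free secondary alcohol into the ketone under buffered, non-basic conditions, so the β-hydroxy ketone does not undergo retro-aldol cleavage and the γ-mesyloxy alcohol is not ionized.

Step 17
Reactants: 27 8-ketone
Product: 28 8β-alcohol (anti to the C10 hydroxyl, cis to C11)
Conditions: Me4NBH(OAc)3, MeCN–AcOH, −30 °C
Reagents that add atoms: none
Why: The tertiary C10 hydroxyl exchanges onto boron and delivers hydride to C8 from its own face (hydroxyl-directed Evans–Saksena reduction), giving the anti-1,3-diol; this is also the face opposite to the C7 substituent, so the C8 oxygen ends up cis to C11 as in 40.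

Step 18
Reactants: 28 8β-alcohol
Product: 29 fragmentation substrate: cis-fused bicyclo[5.3.0]decane with free C10 hydroxyl (α), C4 methyl (α), C5 mesylate (β), 12,6-lactone, C8β triethylsilyl ether, C1 and C3 tert-butyldimethylsilyl ethers
Conditions: Et3SiOTf, 2,6-lutidine, CH2Cl2, −78 °C
Reagents that add atoms: triethylsilyl trifluoromethanesulfonate, CC[Si](CC)(CC)OS(=O)(=O)C(F)(F)F
Why: Low-temperature silylation protects the secondary C8 hydroxyl and leaves the tertiary C10 hydroxyl free; the triethylsilyl ether can later be removed in the presence of the two tert-butyldimethylsilyl ethers.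

Step 19
Reactants: 29 fragmentation substrate
Product: 31 ten-membered (4Z)-en-10-one with 12,6-lactone, via potassium C10 alkoxide 30 (not isolated)
Conditions: KN(SiMe3)2 (1.05 equiv), THF, −78 → 0 °C; pH 7 buffer
Reagents that add atoms: none
Why: The potassium alkoxide 30 pushes electron density into the C4–C10 σ bond, which breaks as the C4=C5 π bond forms and methanesulfonate leaves C5 in one concerted event (Grob fragmentation; the closest known type is the Wharton fragmentation of cyclic 1,3-diol monosulfonates to medium-ring enones). No ring is closed by bond formation: the ten-membered ring appears because the bond shared by the five- and seven-membered rings is cut. No stereocentre is created; C1, C3, C6, C7 and C8 are untouched, and C4 and C5 become trigonal. The alkene geometry is fixed by the ring fusion: in cis-fused 29 the C5 mesylate can lie equatorial on the seven-membered ring, anti-periplanar to C4–C10, with C3 axial at C4 and therefore gauche to C6, so C3 and C6 end up cis on the new double bond (Z). A trans-fused isomer would hold C3 equatorial and anti to C6 and could only give the E alkene, or would have the mesylate anti to the methyl group, which is why 29 is built with the methyl group and the C10 oxygen on the same face. The step needs fragmentation to outrun oxetane formation, E2 loss of the mesylate and attack of the alkoxide on the lactone: a secondary sulfonate next to a quaternary carbon resists substitution, H6 is gauche to the mesylate in the reactive conformer, and one equivalent of base at low temperature leaves no excess to enolize the lactone or the product ketone. Migration of the C1 silyl group to the C10 oxygen is reversible and only the C10 alkoxide can fragment, so it does not divert material.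

Step 20
Reactants: 31 ten-membered (4Z)-en-10-one
Product: 32 10(14)-methylene compound
Conditions: Zn, CH2Br2, TiCl4, THF–CH2Cl2, 0 °C → rt
Reagents that add atoms: dibromomethane, BrCBr
Why: The geminal dizinc–titanium reagent methylenates the hindered, enolizable ketone without base (Takai–Lombardo methylenation), so C1 is not epimerized, the C8 silyloxy group is not eliminated and the lactone is not attacked.

Step 21
Reactants: 32 10(14)-methylene compound
Product: 35 α-methylene lactone (11(13)-ene), via C11 Mannich base 33 (not isolated), via trimethylammonium iodide 34 (not isolated)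
Conditions: LiN(SiMe3)2, THF, −78 °C; CH2=NMe2+ I−, −78 → 0 °C; then MeI, MeOH, rt; then aq. NaHCO3, CH2Cl2
Reagents that add atoms: dimethyl(methylidene)ammonium iodide, C=[N+](C)C.[I-]
Why: The lactone α-protons are the most acidic C–H bonds; the lithium enolate adds to the iminium salt (Mannich reaction) and quaternization followed by mild base eliminates trimethylamine to give the α-methylene lactone.

Step 22
Reactants: 35 α-methylene lactone
Product: 36 8β-alcohol with C1 and C3 tert-butyldimethylsilyl ethers
Conditions: HF·pyridine, pyridine, THF, 0 °C
Reagents that add atoms: none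
Why: Buffered HF·pyridine cleaves the triethylsilyl ether much faster than the secondary tert-butyldimethylsilyl ethers and does not touch the α-methylene lactone (selective desilylation).

Step 23
Reactants: 36 8β-alcohol; 37 angelic acid
Product: 39 8-O-angelate with C1 and C3 tert-butyldimethylsilyl ethers, via angelic 2,4,6-trichlorobenzoic anhydride 38 (not isolated)
Conditions: 2,4,6-Cl3C6H2COCl, Et3N, PhMe, rt; then 36, PhMe, 80 °C
Reagents that add atoms: none
Why: The mixed anhydride 38 acylates the C8 hydroxyl at the less hindered angeloyl carbonyl (Yamaguchi-type esterification run without a nucleophilic amine catalyst), which avoids the conjugate-addition pathway that isomerizes angelates to tiglates.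

Step 24
Reactants: 39 8-O-angelate bis-silyl ether
Product: 40 target CNP0175889.6
Conditions: HF·pyridine, THF, rt
Reagents that add atoms: none
Why: Fluoride in a buffered, non-basic medium removes both tert-butyldimethylsilyl ethers and leaves the angelate, the α-methylene lactone and the three alkenes intact (global desilylation).

## Compound list

1 | furan | c1ccoc1 | starting material
2 | 1,1,3-trichloroacetone | ClCC(=O)C(Cl)Cl | starting material
3 | 2,4-dichloro-8-oxabicyclo[3.2.1]oct-6-en-3-one (C–Cl epimer mixture, centres left undefined) | ClC1C(=O)C(Cl)C2C=CC1O2 | intermediate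
4 | meso-8-oxabicyclo[3.2.1]oct-6-en-3-one | O=C1C[C@H]2C=C[C@@H](C1)O2 | intermediate
5 | trimethylsilyl enol ether (C4=C10) of 4, single enantiomer | C[Si](C)(C)OC1=C[C@H]2C=C[C@@H](C1)O2 | intermediate (not isolated)
6 | 4β-(dimethylaminomethyl)-8-oxabicyclo[3.2.1]oct-6-en-3-one | O=C1[C@H](CN(C)C)[C@H]2C=C[C@@H](C1)O2 | intermediate
7 | trimethylammonium iodide of 6 | O=C1[C@H](C[N+](C)(C)C)[C@H]2C=C[C@@H](C1)O2.[I-] | intermediate (not isolated)
8 | 2-methylene-8-oxabicyclo[3.2.1]oct-6-en-3-one (C4=C15), single enantiomer | O=C1C(=C)[C@H]2C=C[C@@H](C1)O2 | intermediate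
9 | methyl 3,3-dimethoxypropanoate | COC(=O)CC(OC)OC | starting material
10 | 3,3-dimethoxypropanal | O=CCC(OC)OC | intermediate
11 | lithium enolate (C4=C10, C4 methyl) | [Li]OC1=C(C)[C@H]2C=C[C@@H](C1)O2 | intermediate (not isolated)
12 | aldol adduct: C4 α-methyl, β-(1-hydroxy-3,3-dimethoxypropyl) | O=C1[C@](C)([C@@H](O)CC(OC)OC)[C@H]2C=C[C@@H](C1)O2 | intermediate
13 | C3 tert-butyldimethylsilyl ether of 12 | O=C1[C@](C)([C@@H](O[Si](C)(C)C(C)(C)C)CC(OC)OC)[C@H]2C=C[C@@H](C1)O2 | intermediate
14 | 6β,7β-epoxide of 13 | O=C1[C@](C)([C@@H](O[Si](C)(C)C(C)(C)C)CC(OC)OC)[C@H]2[C@@H]3O[C@@H]3[C@@H](C1)O2 | intermediate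
15 | lithium C5 alkoxide of the ring-opened epoxy enone | O=C1C=C[C@H]2O[C@H]2[C@@H](O[Li])[C@@]1(C)[C@@H](O[Si](C)(C)C(C)(C)C)CC(OC)OC | intermediate (not isolated)
16 | 6β,7β-epoxy-cyclohept-8-en-10-one, C5β mesylate | O=C1C=C[C@H]2O[C@H]2[C@@H](OS(C)(=O)=O)[C@@]1(C)[C@@H](O[Si](C)(C)C(C)(C)C)CC(OC)OC | intermediate
17 | Meldrum's acid | CC1(C)OC(=O)CC(=O)O1 | starting material
18 | C7β-alkylated Meldrum's acid with free C6β hydroxyl | O=C1C=C[C@@H](C2C(=O)OC(C)(C)OC2=O)[C@@H](O)[C@@H](OS(C)(=O)=O)[C@@]1(C)[C@@H](O[Si](C)(C)C(C)(C)C)CC(OC)OC | intermediate (not isolated)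
19 | 11-carboxy-12,6-lactone (C11 epimers, centre left undefined) | O=C1C=C[C@H]2C(C(=O)O)C(=O)O[C@H]2[C@@H](OS(C)(=O)=O)[C@@]1(C)[C@@H](O[Si](C)(C)C(C)(C)C)CC(OC)OC | intermediate (not isolated)
20 | cis-fused 12,6-lactone, cyclohept-8-en-10-one, C5β mesylate | O=C1C=C[C@H]2CC(=O)O[C@H]2[C@@H](OS(C)(=O)=O)[C@@]1(C)[C@@H](O[Si](C)(C)C(C)(C)C)CC(OC)OC | intermediate
21 | 8α-pinacolboryl-10-ketone | O=C1C[C@H](B3OC(C)(C)C(C)(C)O3)[C@H]2CC(=O)O[C@H]2[C@@H](OS(C)(=O)=O)[C@@]1(C)[C@@H](O[Si](C)(C)C(C)(C)C)CC(OC)OC | intermediate (not isolated)
22 | 8α-hydroxy-10-ketone | O=C1C[C@H](O)[C@H]2CC(=O)O[C@H]2[C@@H](OS(C)(=O)=O)[C@@]1(C)[C@@H](O[Si](C)(C)C(C)(C)C)CC(OC)OC | intermediate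
23 | 8α-triethylsilyloxy-10-keto C1 aldehyde | O=C1C[C@H](O[Si](CC)(CC)CC)[C@H]2CC(=O)O[C@H]2[C@@H](OS(C)(=O)=O)[C@@]1(C)[C@@H](O[Si](C)(C)C(C)(C)C)CC=O | intermediate
24 | cis-fused bicyclo[5.3.0]decane 1,10-cis-diol | C1C(=O)O[C@H]2[C@@H](OS(C)(=O)=O)[C@@]3(C)[C@@H](O[Si](C)(C)C(C)(C)C)C[C@H](O)[C@@]3(O)C[C@H](O[Si](CC)(CC)CC)[C@@H]12 | intermediate
25 | C1 tert-butyldimethylsilyl ether of 24 | C1C(=O)O[C@H]2[C@@H](OS(C)(=O)=O)[C@@]3(C)[C@@H](O[Si](C)(C)C(C)(C)C)C[C@H](O[Si](C)(C)C(C)(C)C)[C@@]3(O)C[C@H](O[Si](CC)(CC)CC)[C@@H]12 | intermediate
26 | 8α-alcohol | C1C(=O)O[C@H]2[C@@H](OS(C)(=O)=O)[C@@]3(C)[C@@H](O[Si](C)(C)C(C)(C)C)C[C@H](O[Si](C)(C)C(C)(C)C)[C@@]3(O)C[C@H](O)[C@@H]12 | intermediate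
27 | 8-ketone | C1C(=O)O[C@H]2[C@@H](OS(C)(=O)=O)[C@@]3(C)[C@@H](O[Si](C)(C)C(C)(C)C)C[C@H](O[Si](C)(C)C(C)(C)C)[C@@]3(O)CC(=O)[C@@H]12 | intermediate
28 | 8β-alcohol | C1C(=O)O[C@H]2[C@@H](OS(C)(=O)=O)[C@@]3(C)[C@@H](O[Si](C)(C)C(C)(C)C)C[C@H](O[Si](C)(C)C(C)(C)C)[C@@]3(O)C[C@@H](O)[C@@H]12 | intermediate
29 | fragmentation substrate (cis-fused; C10 OH, C5β OMs, C8β OSiEt3) | C1C(=O)O[C@H]2[C@@H](OS(C)(=O)=O)[C@@]3(C)[C@@H](O[Si](C)(C)C(C)(C)C)C[C@H](O[Si](C)(C)C(C)(C)C)[C@@]3(O)C[C@@H](O[Si](CC)(CC)CC)[C@@H]12 | intermediate
30 | potassium C10 alkoxide of 29 | C1C(=O)O[C@H]2[C@@H](OS(C)(=O)=O)[C@@]3(C)[C@@H](O[Si](C)(C)C(C)(C)C)C[C@H](O[Si](C)(C)C(C)(C)C)[C@@]3(O[K])C[C@@H](O[Si](CC)(CC)CC)[C@@H]12 | intermediate (not isolated)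
31 | ten-membered (4Z)-en-10-one, 12,6-lactone | C1C(=O)O[C@H]2/C=C(/C)[C@@H](O[Si](C)(C)C(C)(C)C)C[C@H](O[Si](C)(C)C(C)(C)C)C(=O)C[C@@H](O[Si](CC)(CC)CC)[C@@H]12 | intermediate
32 | 10(14)-methylene compound | C1C(=O)O[C@H]2/C=C(/C)[C@@H](O[Si](C)(C)C(C)(C)C)C[C@H](O[Si](C)(C)C(C)(C)C)C(=C)C[C@@H](O[Si](CC)(CC)CC)[C@@H]12 | intermediate
33 | 11-(dimethylaminomethyl) lactone (C11 epimers, centre left undefined) | CN(C)CC1C(=O)O[C@H]2/C=C(/C)[C@@H](O[Si](C)(C)C(C)(C)C)C[C@H](O[Si](C)(C)C(C)(C)C)C(=C)C[C@@H](O[Si](CC)(CC)CC)[C@@H]12 | intermediate (not isolated)
34 | trimethylammonium iodide of 33 | C[N+](C)(C)CC1C(=O)O[C@H]2/C=C(/C)[C@@H](O[Si](C)(C)C(C)(C)C)C[C@H](O[Si](C)(C)C(C)(C)C)C(=C)C[C@@H](O[Si](CC)(CC)CC)[C@@H]12.[I-] | intermediate (not isolated)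
35 | α-methylene lactone, 8-O-triethylsilyl, 1,3-bis-O-tert-butyldimethylsilyl | C=C1C(=O)O[C@H]2/C=C(/C)[C@@H](O[Si](C)(C)C(C)(C)C)C[C@H](O[Si](C)(C)C(C)(C)C)C(=C)C[C@@H](O[Si](CC)(CC)CC)[C@@H]12 | intermediate
36 | 8β-alcohol, 1,3-bis-O-tert-butyldimethylsilyl | C=C1C(=O)O[C@H]2/C=C(/C)[C@@H](O[Si](C)(C)C(C)(C)C)C[C@H](O[Si](C)(C)C(C)(C)C)C(=C)C[C@@H](O)[C@@H]12 | intermediate
37 | angelic acid | C/C=C(/C)C(=O)O | starting material
38 | angelic 2,4,6-trichlorobenzoic anhydride | C/C=C(/C)C(=O)OC(=O)c1c(Cl)cc(Cl)cc1Cl | intermediate (not isolated)
39 | 8-O-angelate, 1,3-bis-O-tert-butyldimethylsilyl | C=C1C(=O)O[C@H]2/C=C(/C)[C@@H](O[Si](C)(C)C(C)(C)C)C[C@H](O[Si](C)(C)C(C)(C)C)C(=C)C[C@@H](OC(=O)/C(C)=C\C)[C@@H]12 | intermediate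
40 | CNP0175889.6 (8-angeloyloxy-1,3-dihydroxygermacra-4Z,10(14),11(13)-trien-12,6-olide) | C=C1C(=O)O[C@H]2/C=C(/C)[C@@H](O)C[C@H](O)C(=C)C[C@@H](OC(=O)/C(C)=C\C)[C@@H]12 | target

## Step count and least certain steps

Total: 24 steps. Longest linear sequence: 23 steps (steps 1–4 and 6–24); step 5 is a one-step branch.

Step 19 (key step). The seven-membered ring may prefer the conformer with an axial mesylate, because the reactive conformer holds C3, the C6 oxygen and the C8 oxygen syn-axial. In that case acyl transfer from the lactone to the C10 alkoxide, or base-induced loss of the mesylate toward C6, could outrun the fragmentation. The fallback avoids a free amide base altogether: 29 is silylated at the tertiary oxygen (Me3SiOTf, 2,6-lutidine) to the C10 trimethylsilyl ether F1, and the donor is then unmasked in situ with Bu4NF in THF at low temperature, so that the alkoxide is generated only transiently and under buffered conditions. This desilylative fragmentation comes back to the route at 31.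

Step 6. The aldol addition of a tetrasubstituted enolate may show poor simple diastereoselection at C3, because the methyl group on the enolate carbon erodes the difference between the two chair transition states. The fallback moves control of C3 from the transition state to a reagent: 12, as its C3 epimer mixture, is oxidized (Dess–Martin periodinane) to the 1,3-diketone F2. The more accessible side-chain ketone is then reduced with an oxazaborolidine catalyst and catecholborane (CBS reduction), which returns 12.

Step 10. The soft nucleophile may attack the π-allyl terminus C9 instead of C7, or the π-allyl alkoxide may lose a β-hydride to give a ketone. The fallback builds the lactone by cycloaddition and oxidation on the rigid bicycle: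
- 13 is treated with dichloroketene (Cl3CCOCl, Zn) to give the exo dichlorocyclobutanone F3;
- F3 is dechlorinated (Zn, AcOH) to F4;
- Baeyer–Villiger oxidation (H2O2, AcOH) gives the bicyclic lactone F5;
- the bridge of F5 is then opened as in step 9 (LiN(SiMe3)2, then MeSO2Cl), which returns the route at 20.

The weak point of this fallback is the regiochemistry of the ketene addition, which rests only on the remote difference between the C4 and C9 sides.

Step 11. The copper boryl species may be intercepted by the mesylate, or the catalytic alkoxide may deprotonate C7 and trigger loss of the lactone oxygen from C6. The fallback replaces conjugate borylation by epoxidation and reductive opening: 20 is epoxidized with t-BuOOH and a hindered amidine base to the α,β-epoxy ketone F6, and SmI2 in THF–MeOH at low temperature cleaves the Cα–O bond to return 22.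

Step 23. Isomerization of the angeloyl unit to the tigloyl unit, or sluggish acylation of the hindered C8 hydroxyl, is possible. The fallback makes the Z double bond on the substrate: 36 is esterified with 2-[bis(2,2,2-trifluoroethoxy)phosphoryl]propanoic acid (carbodiimide coupling) to the phosphonate ester F7, and a Z-selective Horner–Wadsworth–Emmons reaction of the Still–Gennari type with acetaldehyde (KN(SiMe3)2, 18-crown-6, THF, −78 °C) returns 39.

## Further compounds

F1 | step 19 | C10 trimethylsilyl ether of 29 | C1C(=O)O[C@H]2[C@@H](OS(C)(=O)=O)[C@@]3(C)[C@@H](O[Si](C)(C)C(C)(C)C)C[C@H](O[Si](C)(C)C(C)(C)C)[C@@]3(O[Si](C)(C)C)C[C@@H](O[Si](CC)(CC)CC)[C@@H]12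
F2 | step 6 | C3 ketone (1,3-diketone) from 12 | O=C1[C@](C)(C(=O)CC(OC)OC)[C@H]2C=C[C@@H](C1)O2
F3 | step 10 | exo dichlorocyclobutanone on C6/C7 of 13 (carbonyl on C6) | O=C1[C@](C)([C@@H](O[Si](C)(C)C(C)(C)C)CC(OC)OC)[C@H]2[C@@H]3C(=O)C(Cl)(Cl)[C@@H]3[C@@H](C1)O2
F4 | step 10 | exo cyclobutanone | O=C1[C@](C)([C@@H](O[Si](C)(C)C(C)(C)C)CC(OC)OC)[C@H]2[C@@H]3C(=O)C[C@@H]3[C@@H](C1)O2
F5 | step 10 | exo cis-fused 12,6-lactone on the oxabicycle | O=C1[C@](C)([C@@H](O[Si](C)(C)C(C)(C)C)CC(OC)OC)[C@H]2[C@@H]3OC(=O)C[C@@H]3[C@@H](C1)O2
F6 | step 11 | 8α,9α-epoxy-10-ketone from 20 | O=C1[C@@H]3O[C@@H]3[C@H]2CC(=O)O[C@H]2[C@@H](OS(C)(=O)=O)[C@@]1(C)[C@@H](O[Si](C)(C)C(C)(C)C)CC(OC)OC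
F7 | step 23 | C8 2-[bis(2,2,2-trifluoroethoxy)phosphoryl]propanoate of 36 (phosphonate α-carbon epimers) | C=C1C(=O)O[C@H]2/C=C(/C)[C@@H](O[Si](C)(C)C(C)(C)C)C[C@H](O[Si](C)(C)C(C)(C)C)C(=C)C[C@@H](OC(=O)C(C)P(=O)(OCC(F)(F)F)OCC(F)(F)F)[C@@H]12
A1 | alternative 1 | target as C3 acetate and C1 triethylsilyl ether | C=C1C(=O)O[C@H]2/C=C(/C)[C@@H](OC(C)=O)C[C@H](O[Si](CC)(CC)CC)C(=C)C[C@@H](OC(=O)/C(C)=C\C)[C@@H]12
A2 | alternative 1 | ten-membered (3Z,5Z)-diene C12 acid | C=C(C(=O)O)[C@H]1/C=C\C(C)=C/C[C@H](O[Si](CC)(CC)CC)C(=C)C[C@H]1OC(=O)/C(C)=C\C
A3 | alternative 2 | target as C1 tert-butyldimethylsilyl ether | C=C1C(=O)O[C@H]2/C=C(/C)[C@@H](O)C[C@H](O[Si](C)(C)C(C)(C)C)C(=C)C[C@@H](OC(=O)/C(C)=C\C)[C@@H]12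
A4 | alternative 2 | open-chain lactone with Z vinyl iodide at C4 and C3 aldehyde | C=C1C(=O)O[C@@H](/C=C(/C)I)[C@H]1[C@H](OC(=O)/C(C)=C\C)CC(=C)[C@@H](O[Si](C)(C)C(C)(C)C)CC=O
A5 | alternative 3 | ten-membered (4Z)-en-3-one with C1 silyl ether and C10=C14 | C=C(CO[Si](CC)(CC)CC)[C@H]1[C@@H](O[Si](CC)(CC)CC)/C=C(/C)C(=O)C[C@H](O[Si](C)(C)C(C)(C)C)C(=C)C[C@H]1OCc2ccc(OC)cc2
A6 | alternative 3 | ten-membered 2-methylene cyclic enol ether (oxygen between C3 and C14) | C=C(CO[Si](CC)(CC)CC)[C@H]1[C@@H](O[Si](CC)(CC)CC)/C=C(/C)C(=C)OC/C(=C/O[Si](C)(C)C(C)(C)C)C[C@H]1OCc2ccc(OC)cc2
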